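**Retrosynthetic overview**

1. Last step: CrCl2 closes the fully oxidised, fully acylated seco-aldehyde 17 at C6–C7 (the farnesyl C1–C10 bond of the germacrane pathway) to give the ten-membered carbocycle, and the new C6 alkoxide then closes the 12,6-lactone in the same flask; nothing is done afterwards.
2. 17 comes from Sharpless epoxidation of the neryl-type alcohol 15 (4,5-oxirane, made before the carbocycle) and oxidation; the C8 ester comes from alcohol 10 and (S)-2-methylglycidate 11 (side-chain oxirane bought in).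
3. 10 comes from acetolysis, with inversion at C9, of the trans vinyl oxirane 9; 9 comes from organocatalytic epoxidation of dienal 6, vinylalumination and SN2′ chlorination.
4. 6 comes from Heck coupling of acrolein with the Z α-iodoenoate 5, made by iodo-Wittig olefination of the C1 aldehyde 4 from nerol.
5. Ring order: side-chain oxirane (from 11), transient 8,9-oxirane, 4,5-oxirane, ten-membered ring, γ-lactone.

Assumption: the SMILES is read literally (C2 and C9 cis on C1=C10; cis 4,5-epoxide with C3 and C6 on the same side; 4R,5S,6S,7R,8S,9R; (2S)-2-methyloxirane-2-carboxylate), and germacrane numbering C1–C15 is used throughout.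

**Route**

Step 1
Reactants: 1 nerol
Product: 2 neryl tert-butyldiphenylsilyl ether
Conditions: TBDPSCl, imidazole, DMF, 0 °C to rt
Reagents that add atoms: tert-butyl(chloro)diphenylsilane, CC(C)(C)[Si](Cl)(c1ccccc1)c1ccccc1
Why: Imidazole-promoted silylation of the primary allylic alcohol gives an ether that survives ozone, palladium and acetic acid; no stereocentre is formed and the Z olefin is untouched.

Step 2
Reactants: 2 neryl tert-butyldiphenylsilyl ether
Product: 4 (4Z)-6-[(tert-butyldiphenylsilyl)oxy]-4-methylhex-4-enal, via secondary ozonide 3 (not isolated)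
Conditions: O3 (1.0 equiv), CH2Cl2, pyridine (cat.), −78 °C; then Me2S, −78 °C to rt
Reagents that add atoms: ozone, [O-][O+]=O
Why: Chemoselective Criegee ozonolysis, in which the electron-rich isopropylidene olefin reacts faster than the Z olefin deactivated by its allylic oxygen and Me2S reduces the ozonide to the C1 aldehyde; no stereocentre is formed.

Step 3
Reactants: 4 (4Z)-6-[(tert-butyldiphenylsilyl)oxy]-4-methylhex-4-enal
Product: 5 methyl (2Z,6Z)-8-[(tert-butyldiphenylsilyl)oxy]-2-iodo-6-methylocta-2,6-dienoate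
Conditions: Ph3P=CHCO2Me, N-iodosuccinimide, CH2Cl2, −20 °C; then 4, 0 °C to rt
Reagents that add atoms: methyl (triphenylphosphoranylidene)acetate, COC(=O)C=P(c1ccccc1)(c1ccccc1)c1ccccc1; N-iodosuccinimide, O=C1CCC(=O)N1I
Why: One-pot halogenation–Wittig olefination, in which the iodinated stabilised ylide gives mainly the Z α-iodoenoate (chain cis to iodine, trans to the ester), which fixes the C1=C10 geometry of the target.

Step 4
Reactants: 5 methyl (2Z,6Z)-8-[(tert-butyldiphenylsilyl)oxy]-2-iodo-6-methylocta-2,6-dienoate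
Product: 6 methyl (2E,6Z)-8-[(tert-butyldiphenylsilyl)oxy]-6-methyl-2-[(1E)-3-oxoprop-1-en-1-yl]octa-2,6-dienoate
Conditions: acrolein (3 equiv), Pd(OAc)2 (5 mol %), Bu4NCl, NaHCO3, DMF, 40 °C
Reagents that add atoms: acrolein, C=CC=O
Why: Phosphine-free Mizoroki–Heck coupling (Jeffery conditions), in which the alkenylpalladium keeps the C1=C10 geometry and syn insertion/syn β-hydride elimination gives the E enal, adding C7–C9 in one step.

Step 5
Reactants: 6 methyl (2E,6Z)-8-[(tert-butyldiphenylsilyl)oxy]-6-methyl-2-[(1E)-3-oxoprop-1-en-1-yl]octa-2,6-dienoate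
Product: 7 methyl (2E,6Z)-8-[(tert-butyldiphenylsilyl)oxy]-2-[(2S,3R)-3-formyloxiran-2-yl]-6-methylocta-2,6-dienoate
Conditions: (R)-2-{bis[3,5-bis(trifluoromethyl)phenyl](trimethylsilyloxy)methyl}pyrrolidine (10 mol %), 35% aq. H2O2, CH2Cl2, rt
Reagents that add atoms: hydrogen peroxide, OO
Why: Jørgensen–Hayashi iminium–enamine epoxidation, in which H2O2 adds to C9 of the catalyst-bound iminium on the face left open by the diarylsilyloxymethyl group and the enamine closes the trans oxirane, setting C8 and C9 under catalyst control while the enoate and the isolated olefin stay inert.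

Step 6
Reactants: 7 methyl (2E,6Z)-8-[(tert-butyldiphenylsilyl)oxy]-2-[(2S,3R)-3-formyloxiran-2-yl]-6-methylocta-2,6-dienoate
Product: 8 methyl (2E,6Z)-8-[(tert-butyldiphenylsilyl)oxy]-2-{(2S,3S)-3-[1-hydroxy-2-(methoxycarbonyl)prop-2-en-1-yl]oxiran-2-yl}-6-methylocta-2,6-dienoate (both C7 epimers)
Conditions: methyl propiolate, i-Bu2AlH, NMO, THF, 0 °C; then 7, 0 °C to rt
Reagents that add atoms: methyl propiolate, C#CC(=O)OC
Why: Vinylalumination (the aluminium variant of the Morita–Baylis–Hillman reaction), in which cis hydroalumination of the propiolate gives an α-aluminoacrylate that adds 1,2 to the aldehyde without amine base; the C7 carbinol forms as a mixture that the next step erases.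

Step 7
Reactants: 8 methyl (2E,6Z)-8-[(tert-butyldiphenylsilyl)oxy]-2-{(2S,3S)-3-[1-hydroxy-2-(methoxycarbonyl)prop-2-en-1-yl]oxiran-2-yl}-6-methylocta-2,6-dienoate
Product: 9 methyl (2E,6Z)-8-[(tert-butyldiphenylsilyl)oxy]-2-{(2S,3S)-3-[(1Z)-3-chloro-2-(methoxycarbonyl)prop-1-en-1-yl]oxiran-2-yl}-6-methylocta-2,6-dienoate
Conditions: N-chlorosuccinimide, Me2S, CH2Cl2, −20 to 0 °C
Reagents that add atoms: N-chlorosuccinimide, O=C1CCC(=O)N1Cl
Why: Corey–Kim activation with allylic transposition (SN2′), in which chloride attacks the terminal methylene of the alkoxysulfonium salt to give the conjugated primary allylic chloride as the favoured Z isomer (C8 cis to CH2Cl), removing the C7 stereocentre under neutral conditions that spare the oxirane.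

Step 8
Reactants: 9 methyl (2E,6Z)-8-[(tert-butyldiphenylsilyl)oxy]-2-{(2S,3S)-3-[(1Z)-3-chloro-2-(methoxycarbonyl)prop-1-en-1-yl]oxiran-2-yl}-6-methylocta-2,6-dienoate
Product: 10 dimethyl (2Z,4S,5R,6E)-5-acetoxy-6-{(4Z)-6-[(tert-butyldiphenylsilyl)oxy]-4-methylhex-4-en-1-ylidene}-2-(chloromethyl)-4-hydroxyhept-2-enedioate
Conditions: glacial AcOH, 25 °C
Reagents that add atoms: acetic acid, CC(=O)O
Why: Acid-mediated SN2 opening of a vinyl oxirane, in which acetic acid attacks C9 (its developing charge is allylic to C1=C10) rather than C8 (a cation there would be conjugated with the C12 ester), and inversion at C9 converts the trans oxirane into the erythro (8S,9R) 8-hydroxy 9-acetate.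

Step 9
Reactants: 11 methyl (2S)-2-methyloxirane-2-carboxylate
Product: 12 potassium (2S)-2-methyloxirane-2-carboxylate
Conditions: KOH (1.0 equiv), EtOH, 0 °C
Reagents that add atoms: potassium hydroxide, [K+].[OH-]
Why: Ester saponification gives the stable glycidate salt, and the quaternary stereocentre cannot epimerise.

Step 10
Reactants: 10 dimethyl (2Z,4S,5R,6E)-5-acetoxy-6-{(4Z)-6-[(tert-butyldiphenylsilyl)oxy]-4-methylhex-4-en-1-ylidene}-2-(chloromethyl)-4-hydroxyhept-2-enedioate; 12 potassium (2S)-2-methyloxirane-2-carboxylate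
Product: 14 dimethyl (2Z,4S,5R,6E)-5-acetoxy-6-{(4Z)-6-[(tert-butyldiphenylsilyl)oxy]-4-methylhex-4-en-1-ylidene}-2-(chloromethyl)-4-{[(2S)-2-methyloxirane-2-carbonyl]oxy}hept-2-enedioate, via (2S)-2-methyloxirane-2-carbonyl chloride 13 (not isolated)
Conditions: 12, (COCl)2, DMF (cat.), CH2Cl2, 0 °C; then 10, 2,4,6-collidine, DMAP (10 mol %), −20 to 0 °C
Reagents that add atoms: none
Why: Esterification through the acid chloride with acylpyridinium catalysis, in which the C8 hydroxyl is the only free alcohol and is acylated with retention while the hindered base spares the allylic chloride.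

Step 11
Reactants: 14 dimethyl (2Z,4S,5R,6E)-5-acetoxy-6-{(4Z)-6-[(tert-butyldiphenylsilyl)oxy]-4-methylhex-4-en-1-ylidene}-2-(chloromethyl)-4-{[(2S)-2-methyloxirane-2-carbonyl]oxy}hept-2-enedioate
Product: 15 dimethyl (2Z,4S,5R,6E)-5-acetoxy-2-(chloromethyl)-6-[(4Z)-6-hydroxy-4-methylhex-4-en-1-ylidene]-4-{[(2S)-2-methyloxirane-2-carbonyl]oxy}hept-2-enedioate
Conditions: HF·pyridine, THF, 0 °C to rt
Reagents that add atoms: none
Why: Fluoride-driven desilylation frees the C6 allylic alcohol while esters, the glycidate oxirane and the allylic chloride tolerate the mildly acidic reagent; no stereocentre is touched.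

Step 12
Reactants: 15 dimethyl (2Z,4S,5R,6E)-5-acetoxy-2-(chloromethyl)-6-[(4Z)-6-hydroxy-4-methylhex-4-en-1-ylidene]-4-{[(2S)-2-methyloxirane-2-carbonyl]oxy}hept-2-enedioate
Product: 16 dimethyl (2Z,4S,5R,6E)-5-acetoxy-2-(chloromethyl)-6-{3-[(2R,3S)-3-(hydroxymethyl)-2-methyloxiran-2-yl]propylidene}-4-{[(2S)-2-methyloxirane-2-carbonyl]oxy}hept-2-enedioate
Conditions: Ti(OiPr)4 (10 mol %), L-(+)-diethyl tartrate (12 mol %), t-BuOOH, 4 Å sieves, CH2Cl2, −20 °C
Reagents that add atoms: tert-butyl hydroperoxide, CC(C)(C)OO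
Why: Katsuki–Sharpless asymmetric epoxidation of the only allylic alcohol, in which L-(+)-tartrate delivers oxygen to the face that gives the cis (4R,5S) oxirane from the Z olefin under reagent control (as nerol gives (2S,3R)-epoxynerol), the other olefins being unreactive enoates.

Step 13
Reactants: 16 dimethyl (2Z,4S,5R,6E)-5-acetoxy-2-(chloromethyl)-6-{3-[(2R,3S)-3-(hydroxymethyl)-2-methyloxiran-2-yl]propylidene}-4-{[(2S)-2-methyloxirane-2-carbonyl]oxy}hept-2-enedioate
Product: 17 dimethyl (2Z,4S,5R,6E)-5-acetoxy-2-(chloromethyl)-6-{3-[(2R,3R)-3-formyl-2-methyloxiran-2-yl]propylidene}-4-{[(2S)-2-methyloxirane-2-carbonyl]oxy}hept-2-enedioate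
Conditions: Dess–Martin periodinane, NaHCO3, CH2Cl2, 0 °C
Reagents that add atoms: none
Why: Dess–Martin oxidation converts the primary epoxy alcohol into the α,β-epoxy aldehyde under buffered conditions that neither open the oxiranes nor epimerise C5 (the descriptor changes only because the priorities change).

Step 14
Reactants: 17 dimethyl (2Z,4S,5R,6E)-5-acetoxy-2-(chloromethyl)-6-{3-[(2R,3R)-3-formyl-2-methyloxiran-2-yl]propylidene}-4-{[(2S)-2-methyloxirane-2-carbonyl]oxy}hept-2-enedioate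
Product: 20 target CNP0274195.2, via allylchromium dichloride 18 (not isolated), via ten-membered hydroxy ester 19 (not isolated)
Conditions: CrCl2 (8 equiv), THF/DMF 4:1, 0.002 M, slow addition of 17 over 10 h, 25 °C
Reagents that add atoms: none
Why: Intramolecular Nozaki–Hiyama (chromium Barbier) allylation followed by lactonisation, in which divalent chromium turns the allylic chloride into an allylchromium species whose γ-carbon C7 adds to the C6 aldehyde through a chair-like transition state, Felkin–Anh attack anti to the oxirane C–O bond setting 6S and the anti (trans-lactone) mode setting 7R, after which the chromium alkoxide acylates on the C12 ester to close the lactone.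

**Compound list**

1 | nerol, (2Z)-3,7-dimethylocta-2,6-dien-1-ol | CC(C)=CCC/C(C)=C\CO | starting material
2 | neryl tert-butyldiphenylsilyl ether | CC(C)=CCC/C(C)=C\CO[Si](c1ccccc1)(c1ccccc1)C(C)(C)C | intermediate
3 | secondary ozonide, 3,3-dimethyl-5-{(3Z)-5-[(tert-butyldiphenylsilyl)oxy]-3-methylpent-3-en-1-yl}-1,2,4-trioxolane | CC1(C)OOC(CC/C(C)=C\CO[Si](c2ccccc2)(c2ccccc2)C(C)(C)C)O1 | intermediate
4 | (4Z)-6-[(tert-butyldiphenylsilyl)oxy]-4-methylhex-4-enal | O=CCC/C(C)=C\CO[Si](c1ccccc1)(c1ccccc1)C(C)(C)C | intermediate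
5 | methyl (2Z,6Z)-8-[(tert-butyldiphenylsilyl)oxy]-2-iodo-6-methylocta-2,6-dienoate | COC(=O)/C(I)=C/CC/C(C)=C\CO[Si](c1ccccc1)(c1ccccc1)C(C)(C)C | intermediate
6 | methyl (2E,6Z)-8-[(tert-butyldiphenylsilyl)oxy]-6-methyl-2-[(1E)-3-oxoprop-1-en-1-yl]octa-2,6-dienoate | O=C/C=C/C(C(=O)OC)=C\CC/C(C)=C\CO[Si](c1ccccc1)(c1ccccc1)C(C)(C)C | intermediate
7 | methyl (2E,6Z)-8-[(tert-butyldiphenylsilyl)oxy]-2-[(2S,3R)-3-formyloxiran-2-yl]-6-methylocta-2,6-dienoate | O=C[C@@H]1O[C@H]1/C(C(=O)OC)=C\CC/C(C)=C\CO[Si](c1ccccc1)(c1ccccc1)C(C)(C)C | intermediate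
8 | methyl (2E,6Z)-8-[(tert-butyldiphenylsilyl)oxy]-2-{(2S,3S)-3-[1-hydroxy-2-(methoxycarbonyl)prop-2-en-1-yl]oxiran-2-yl}-6-methylocta-2,6-dienoate (both C7 epimers) | C=C(C(=O)OC)C(O)[C@@H]1O[C@H]1/C(C(=O)OC)=C\CC/C(C)=C\CO[Si](c1ccccc1)(c1ccccc1)C(C)(C)C | intermediate
9 | methyl (2E,6Z)-8-[(tert-butyldiphenylsilyl)oxy]-2-{(2S,3S)-3-[(1Z)-3-chloro-2-(methoxycarbonyl)prop-1-en-1-yl]oxiran-2-yl}-6-methylocta-2,6-dienoate | ClC/C(C(=O)OC)=C\[C@@H]1O[C@H]1/C(C(=O)OC)=C\CC/C(C)=C\CO[Si](c1ccccc1)(c1ccccc1)C(C)(C)C | intermediate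
10 | dimethyl (2Z,4S,5R,6E)-5-acetoxy-6-{(4Z)-6-[(tert-butyldiphenylsilyl)oxy]-4-methylhex-4-en-1-ylidene}-2-(chloromethyl)-4-hydroxyhept-2-enedioate | ClC/C(C(=O)OC)=C\[C@H](O)[C@H](OC(C)=O)/C(C(=O)OC)=C\CC/C(C)=C\CO[Si](c1ccccc1)(c1ccccc1)C(C)(C)C | intermediate
11 | methyl (2S)-2-methyloxirane-2-carboxylate | COC(=O)[C@]1(C)CO1 | starting material
12 | potassium (2S)-2-methyloxirane-2-carboxylate | [K+].[O-]C(=O)[C@]1(C)CO1 | intermediate
13 | (2S)-2-methyloxirane-2-carbonyl chloride | ClC(=O)[C@]1(C)CO1 | intermediate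
14 | dimethyl (2Z,4S,5R,6E)-5-acetoxy-6-{(4Z)-6-[(tert-butyldiphenylsilyl)oxy]-4-methylhex-4-en-1-ylidene}-2-(chloromethyl)-4-{[(2S)-2-methyloxirane-2-carbonyl]oxy}hept-2-enedioate | ClC/C(C(=O)OC)=C\[C@H](OC(=O)[C@]1(C)CO1)[C@H](OC(C)=O)/C(C(=O)OC)=C\CC/C(C)=C\CO[Si](c1ccccc1)(c1ccccc1)C(C)(C)C | intermediate
15 | dimethyl (2Z,4S,5R,6E)-5-acetoxy-2-(chloromethyl)-6-[(4Z)-6-hydroxy-4-methylhex-4-en-1-ylidene]-4-{[(2S)-2-methyloxirane-2-carbonyl]oxy}hept-2-enedioate | ClC/C(C(=O)OC)=C\[C@H](OC(=O)[C@]1(C)CO1)[C@H](OC(C)=O)/C(C(=O)OC)=C\CC/C(C)=C\CO | intermediate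
16 | dimethyl (2Z,4S,5R,6E)-5-acetoxy-2-(chloromethyl)-6-{3-[(2R,3S)-3-(hydroxymethyl)-2-methyloxiran-2-yl]propylidene}-4-{[(2S)-2-methyloxirane-2-carbonyl]oxy}hept-2-enedioate | ClC/C(C(=O)OC)=C\[C@H](OC(=O)[C@]1(C)CO1)[C@H](OC(C)=O)/C(C(=O)OC)=C\CC[C@@]1(C)O[C@H]1CO | intermediate
17 | dimethyl (2Z,4S,5R,6E)-5-acetoxy-2-(chloromethyl)-6-{3-[(2R,3R)-3-formyl-2-methyloxiran-2-yl]propylidene}-4-{[(2S)-2-methyloxirane-2-carbonyl]oxy}hept-2-enedioate | ClC/C(C(=O)OC)=C\[C@H](OC(=O)[C@]1(C)CO1)[C@H](OC(C)=O)/C(C(=O)OC)=C\CC[C@@]1(C)O[C@H]1C=O | intermediate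
18 | allylchromium dichloride of 17 (CrCl2 on C13) | Cl[Cr](Cl)C/C(C(=O)OC)=C\[C@H](OC(=O)[C@]1(C)CO1)[C@H](OC(C)=O)/C(C(=O)OC)=C\CC[C@@]1(C)O[C@H]1C=O | intermediate
19 | ten-membered hydroxy ester, dimethyl 9-acetoxy-4,5-epoxy-6-hydroxy-8-{[(2S)-2-methyloxirane-2-carbonyl]oxy}germacra-1(10),11(13)-diene-12,14-dioate with the ring configuration of 20 | C=C(C(=O)OC)[C@@H]1[C@H](OC(=O)[C@]2(C)CO2)[C@H](OC(C)=O)/C(C(=O)OC)=C\CC[C@@]2(C)O[C@H]2[C@H]1O | intermediate
20 | CNP0274195.2, methyl (4R,5S,6S,7R,8S,9R)-9-acetoxy-4,5-epoxy-8-{[(2S)-2-methyloxirane-2-carbonyl]oxy}germacra-1(10),11(13)-dien-12,6-olid-14-oate, C2 and C9 cis on C1=C10 | C=C1C(=O)O[C@H]2[C@H]1[C@H](OC(=O)[C@]1(C)CO1)[C@H](OC(C)=O)/C(C(=O)OC)=C\CC[C@@]1(C)O[C@@H]21 | target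

**Totals and risks**

Total step count: 14. Longest linear sequence: 13 (steps 1–8 and 10–14).

Step 14 is the most likely to fail. The allylchromium species 18 carries an acyloxy group at C8, so vinylogous reductive elimination to a diene can compete with the slow ten-membered closure. The C8/C9 centres may also be mismatched with the Felkin/anti preference that sets C6 and C7. The fallback carries the C8 oxygen through the closure as an ether and acylates last. It sets out from 10. 4-Methoxybenzyl trichloroacetimidate with catalytic La(OTf)3 gives dimethyl (2Z,4S,5R,6E)-5-acetoxy-6-{(4Z)-6-[(tert-butyldiphenylsilyl)oxy]-4-methylhex-4-en-1-ylidene}-2-(chloromethyl)-4-[(4-methoxybenzyl)oxy]hept-2-enedioate F4. HF·pyridine gives dimethyl (2Z,4S,5R,6E)-5-acetoxy-2-(chloromethyl)-6-[(4Z)-6-hydroxy-4-methylhex-4-en-1-ylidene]-4-[(4-methoxybenzyl)oxy]hept-2-enedioate F5. Sharpless epoxidation as in step 12 gives dimethyl (2Z,4S,5R,6E)-5-acetoxy-2-(chloromethyl)-6-{3-[(2R,3S)-3-(hydroxymethyl)-2-methyloxiran-2-yl]propylidene}-4-[(4-methoxybenzyl)oxy]hept-2-enedioate F6. Dess–Martin oxidation gives dimethyl (2Z,4S,5R,6E)-5-acetoxy-2-(chloromethyl)-6-{3-[(2R,3R)-3-formyl-2-methyloxiran-2-yl]propylidene}-4-[(4-methoxybenzyl)oxy]hept-2-enedioate F7. CrCl2 closure with in situ lactonisation, now with a poor leaving group at C8, gives methyl 9-acetoxy-4,5-epoxy-8-[(4-methoxybenzyl)oxy]germacra-1(10),11(13)-dien-12,6-olid-14-oate with the configuration of 20 F8. DDQ in wet CH2Cl2 gives methyl 9-acetoxy-4,5-epoxy-8-hydroxygermacra-1(10),11(13)-dien-12,6-olid-14-oate with the configuration of 20 F9. Acylation with 13 (Et3N, DMAP) then rejoins the route at 20.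

Step 8 is the second risk. Acetic acid may attack C8, or C1 in an SN2′ sense, instead of C9. The fallback opens the oxirane by directed delivery before the allylic chloride is made. It sets out from 8. Ti(OiPr)4 and AcOH open the 2,3-epoxy alcohol at the carbon remote from the carbinol (C9) with inversion, giving dimethyl (4S,5R,6E)-5-acetoxy-6-{(4Z)-6-[(tert-butyldiphenylsilyl)oxy]-4-methylhex-4-en-1-ylidene}-3,4-dihydroxy-2-methylideneheptanedioate (both C3 epimers) F3. N-Chlorosuccinimide/Me2S at −20 °C then reacts only at the activated allylic carbinol with SN2′ transposition, and the fallback comes back to the route at 10.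

Step 5 is the third risk. The cross-conjugated dienal may epoxidise with low facial or site selectivity. The fallback replaces the aminocatalytic step with a hydroxyl-directed one. It sets out from 6. NaBH4/CeCl3·7H2O reduces the aldehyde 1,2 to methyl (2E,6Z)-8-[(tert-butyldiphenylsilyl)oxy]-2-[(1E)-3-hydroxyprop-1-en-1-yl]-6-methylocta-2,6-dienoate F1. Sharpless epoxidation with Ti(OiPr)4, L-(+)-diethyl tartrate and t-BuOOH gives methyl (2E,6Z)-8-[(tert-butyldiphenylsilyl)oxy]-2-[(2S,3S)-3-(hydroxymethyl)oxiran-2-yl]-6-methylocta-2,6-dienoate F2. Dess–Martin oxidation then comes back to the route at 7.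

**Further compounds**

F1 | step 5 | methyl (2E,6Z)-8-[(tert-butyldiphenylsilyl)oxy]-2-[(1E)-3-hydroxyprop-1-en-1-yl]-6-methylocta-2,6-dienoate | OC/C=C/C(C(=O)OC)=C\CC/C(C)=C\CO[Si](c1ccccc1)(c1ccccc1)C(C)(C)C
F2 | step 5 | methyl (2E,6Z)-8-[(tert-butyldiphenylsilyl)oxy]-2-[(2S,3S)-3-(hydroxymethyl)oxiran-2-yl]-6-methylocta-2,6-dienoate | OC[C@@H]1O[C@H]1/C(C(=O)OC)=C\CC/C(C)=C\CO[Si](c1ccccc1)(c1ccccc1)C(C)(C)C
F3 | step 8 | dimethyl (4S,5R,6E)-5-acetoxy-6-{(4Z)-6-[(tert-butyldiphenylsilyl)oxy]-4-methylhex-4-en-1-ylidene}-3,4-dihydroxy-2-methylideneheptanedioate (both C3 epimers) | C=C(C(=O)OC)C(O)[C@H](O)[C@H](OC(C)=O)/C(C(=O)OC)=C\CC/C(C)=C\CO[Si](c1ccccc1)(c1ccccc1)C(C)(C)C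
F4 | step 14 | dimethyl (2Z,4S,5R,6E)-5-acetoxy-6-{(4Z)-6-[(tert-butyldiphenylsilyl)oxy]-4-methylhex-4-en-1-ylidene}-2-(chloromethyl)-4-[(4-methoxybenzyl)oxy]hept-2-enedioate | ClC/C(C(=O)OC)=C\[C@H](OCc1ccc(OC)cc1)[C@H](OC(C)=O)/C(C(=O)OC)=C\CC/C(C)=C\CO[Si](c1ccccc1)(c1ccccc1)C(C)(C)C
F5 | step 14 | dimethyl (2Z,4S,5R,6E)-5-acetoxy-2-(chloromethyl)-6-[(4Z)-6-hydroxy-4-methylhex-4-en-1-ylidene]-4-[(4-methoxybenzyl)oxy]hept-2-enedioate | ClC/C(C(=O)OC)=C\[C@H](OCc1ccc(OC)cc1)[C@H](OC(C)=O)/C(C(=O)OC)=C\CC/C(C)=C\CO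
F6 | step 14 | dimethyl (2Z,4S,5R,6E)-5-acetoxy-2-(chloromethyl)-6-{3-[(2R,3S)-3-(hydroxymethyl)-2-methyloxiran-2-yl]propylidene}-4-[(4-methoxybenzyl)oxy]hept-2-enedioate | ClC/C(C(=O)OC)=C\[C@H](OCc1ccc(OC)cc1)[C@H](OC(C)=O)/C(C(=O)OC)=C\CC[C@@]1(C)O[C@H]1CO
F7 | step 14 | dimethyl (2Z,4S,5R,6E)-5-acetoxy-2-(chloromethyl)-6-{3-[(2R,3R)-3-formyl-2-methyloxiran-2-yl]propylidene}-4-[(4-methoxybenzyl)oxy]hept-2-enedioate | ClC/C(C(=O)OC)=C\[C@H](OCc1ccc(OC)cc1)[C@H](OC(C)=O)/C(C(=O)OC)=C\CC[C@@]1(C)O[C@H]1C=O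
F8 | step 14 | methyl 9-acetoxy-4,5-epoxy-8-[(4-methoxybenzyl)oxy]germacra-1(10),11(13)-dien-12,6-olid-14-oate with the configuration of 20 | C=C1C(=O)O[C@H]2[C@H]1[C@H](OCc1ccc(OC)cc1)[C@H](OC(C)=O)/C(C(=O)OC)=C\CC[C@@]1(C)O[C@@H]21
F9 | step 14 | methyl 9-acetoxy-4,5-epoxy-8-hydroxygermacra-1(10),11(13)-dien-12,6-olid-14-oate with the configuration of 20 | C=C1C(=O)O[C@H]2[C@H]1[C@H](O)[C@H](OC(C)=O)/C(C(=O)OC)=C\CC[C@@]1(C)O[C@@H]21
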